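**Strategy.** In 2H-chromene numbering, the enol-ether double bond C8=C8a lies between the ring oxygen O1 and the carbonyl-type carbon C7. This unit is read as the retron of a ketene–ynol ether [2+2] cycloaddition. A dialkylketene (C4a=C7=O), released from a hindered aryl ester enolate, is tethered through C4–C3–C2–O1 to an ynol ether (C8≡C8a). One operation closes the oxane ring A and a cyclobutenone, forging C7–C8, C8a–C4a and the quaternary centre. The temporary C7–C4a bond is then opened by two-carbon insertion (C6, C5) with an acetate enolate to give ring B. A sulfide at C3, set by Shi epoxidation and thiolate opening, steers C4a and finally leaves as the C3=C4 alkene.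

Key step: step 6

Remark on the chemistry: ring A is the pyran ring and ring B the carbocycle; the enolised β-triketone is drawn in the tautomer of the target SMILES. Compounds 9 and 11–13 are mixtures of epimers at the ester α-carbon (future C4a), which becomes trigonal in enolate 14.

Step 1
Reactants: 1 5-methylhex-4-enoic acid; 2 2,6-di-tert-butyl-4-methylphenol (BHT)
Product: 4 2,6-di-tert-butyl-4-methylphenyl 5-methylhex-4-enoate, via 5-methylhex-4-enoyl chloride 3 (not isolated)
Conditions: (COCl)2, cat. DMF, CH2Cl2, 0 → 20 °C; then 2, n-BuLi, THF, 0 → 20 °C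
Reagents that add atoms: none
Why: Acid chloride formation and O-acylation of the lithium aryloxide (esterification) should give the BHT ester, which resists nucleophiles in the later organolithium steps and serves as the latent ketene precursor.

Step 2
Reactants: 4 2,6-di-tert-butyl-4-methylphenyl 5-methylhex-4-enoate
Product: 5 2,6-di-tert-butyl-4-methylphenyl 3-[(2R)-3,3-dimethyloxiran-2-yl]propanoate
Conditions: D-fructose-derived Shi ketone (1,2:4,5-di-O-isopropylidene-β-D-erythro-2,3-hexodiulo-2,6-pyranose, 30 mol %), KHSO5 (as 2KHSO5·KHSO4·K2SO4), K2CO3, Bu4NHSO4, MeCN–CH2(OMe)2 / aq. Na2B4O7 buffer, 0 °C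
Reagents that add atoms: potassium peroxymonosulfate (KHSO5), [K+].[O-]S(=O)(=O)OO
Why: Shi asymmetric epoxidation, in which the chiral dioxirane delivers oxygen to one face of the trisubstituted alkene through a spiro transition state, should give the (R)-epoxide, and the hindered aryl ester should survive the basic buffer.

Step 3
Reactants: 5 2,6-di-tert-butyl-4-methylphenyl 3-[(2R)-3,3-dimethyloxiran-2-yl]propanoate; 6 benzenethiol (thiophenol)
Product: 7 2,6-di-tert-butyl-4-methylphenyl (4S)-5-hydroxy-5-methyl-4-(phenylsulfanyl)hexanoate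
Conditions: PhSH (6), K2CO3 (0.2 equiv), MeOH–THF, 40 °C
Reagents that add atoms: none
Why: Base-catalysed SN2 opening of the epoxide by thiolate at the less substituted carbon with inversion should set the (S)-sulfide centre C3 and free the tertiary hydroxyl O1–H, while the hindered ester should not lactonise.

Step 4
Reactants: 7 2,6-di-tert-butyl-4-methylphenyl (4S)-5-hydroxy-5-methyl-4-(phenylsulfanyl)hexanoate; 8 1-bromo-3-methylbut-2-ene (prenyl bromide)
Product: 9 2,6-di-tert-butyl-4-methylphenyl (2RS,4S)-5-hydroxy-5-methyl-2-(3-methylbut-2-en-1-yl)-4-(phenylsulfanyl)hexanoate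
Conditions: LiN(iPr)2 (2.2 equiv), THF, −78 °C; then 8, DMPU, −78 → −40 °C; aq. NH4Cl
Reagents that add atoms: none
Why: Ester enolate α-alkylation with an allylic bromide (the alkoxide is carried as its lithium salt) is run below the temperature at which BHT ester enolates fragment, and the uncontrolled new centre is of no consequence because it becomes trigonal in step 6.

Step 5
Reactants: 9 2,6-di-tert-butyl-4-methylphenyl (2RS,4S)-5-hydroxy-5-methyl-2-(3-methylbut-2-en-1-yl)-4-(phenylsulfanyl)hexanoate; 10 trichloroethene; 8 1-bromo-3-methylbut-2-ene (prenyl bromide)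
Product: 13 2,6-di-tert-butyl-4-methylphenyl (2RS,4S)-5-methyl-5-[(5-methylhex-4-en-1-yn-1-yl)oxy]-2-(3-methylbut-2-en-1-yl)-4-(phenylsulfanyl)hexanoate, via (E)-1,2-dichlorovinyl ether 11 (not isolated), via lithium alkoxyacetylide 12 (not isolated)
Conditions: KH (1.05 equiv), THF, −20 °C; 10, −50 → 20 °C; n-BuLi (2.1 equiv), −78 → −40 °C; 8, DMPU, −78 → −20 °C; basic alumina
Reagents that add atoms: none
Why: The one-pot trichloroethene route to ynol ethers (alkoxide addition to dichloroethyne formed in situ, then β-elimination and chlorine–lithium exchange, then SN2 alkylation of the acetylide) should give the tertiary ynol ether, and the saturated C3–C4 tether rules out the facile [3,3] shift of allyl alkynyl ethers.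

Step 6
Reactants: 13 2,6-di-tert-butyl-4-methylphenyl (2RS,4S)-5-methyl-5-[(5-methylhex-4-en-1-yn-1-yl)oxy]-2-(3-methylbut-2-en-1-yl)-4-(phenylsulfanyl)hexanoate
Product: 16 (4S,6R)-3,3-dimethyl-6,8-bis(3-methylbut-2-en-1-yl)-4-(phenylsulfanyl)-2-oxabicyclo[4.2.0]oct-1(8)-en-7-one, via potassium ester enolate 14 (not isolated), via dialkylketene 15 (not isolated)
Conditions: KN(SiMe3)2 (1.1 equiv), THF (0.005 M), −78 → 0 °C; aq. NH4Cl
Reagents that add atoms: none
Why: KN(SiMe3)2 converts the hindered aryl ester into enolate 14, which above about −20 °C expels the non-nucleophilic aryloxide (E1cB) to release dialkylketene 15; the tethered ynol ether then adds across the ketene C=C in an asynchronous [2+2] cycloaddition in which its nucleophilic carbon C8 bonds to the ketene carbonyl carbon C7 and the ketene α-carbon C4a bonds to the oxygen-bearing C8a. The closest known reaction type is the ketene–alkoxyalkyne [2+2] route to 3-alkoxycyclobutenones, here in its intramolecular form. The four-membered ring closes by both new bonds in the cycloaddition itself, and ring A closes through the C8a–C4a bond as a six-membered, chair-like array of the O1–C2–C3–C4 tether, helped by the gem-dimethyl group. The new stereocentre C4a is controlled by C3: the prenyl group is forced pseudo-axial on ring A because C7 lies in the cyclobutenone plane, so closure through the chair with equatorial SPh should give the trans (4S,6R) isomer, and both ester epimers converge because C4a is trigonal in 15. The step needs regioselectivity (C7 to C8, C4a to C8a), which the normal ketene/ynol ether polarity and the tether length secure together, and ring closure faster than ketene dimerisation or ynol ether decay, which high dilution and low temperature secure; because C4a becomes trigonal again and is re-set under the same control in step 7, a modest diastereomer ratio here is tolerable.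

Step 7
Reactants: 16 (4S,6R)-3,3-dimethyl-6,8-bis(3-methylbut-2-en-1-yl)-4-(phenylsulfanyl)-2-oxabicyclo[4.2.0]oct-1(8)-en-7-one; 17 ethyl acetate
Product: 20 (3S,4aR)-7-hydroxy-2,2-dimethyl-4a,8-bis(3-methylbut-2-en-1-yl)-3-(phenylsulfanyl)-3,4-dihydro-2H-chromen-5(4aH)-one, via lithium cyclobutenoxide 18 (not isolated), via ring-opened lithium dienolate 19 (not isolated)
Conditions: 17 and LiN(iPr)2 (2.5 equiv each), THF, −78 °C; then 16, −78 → 20 °C; aq. NH4Cl
Reagents that add atoms: none
Why: Proposed new method: the ester enolate should add 1,2 to the strained C7 carbonyl to give cyclobutenoxide 18, whose oxyanion-accelerated conrotatory 4π ring opening (O− outward, C7–C4a cleaved) gives dienolate 19 with the CH2CO2Et arm cis to C4a, and the nucleophilic γ-carbon C4a then attacks the ester carbonyl (Dieckmann-type closure, loss of ethoxide) to form ring B; the final configuration at C4a should arise from attack through the ring A half-chair with equatorial SPh, so that the prenyl group ends pseudo-axial and trans to sulfur (4aR) from either C6 epimer of 16; the closest known reaction types are the alkoxide-accelerated ring opening of organolithium adducts of cyclobutenones and the Dieckmann condensation.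

Step 8
Reactants: 20 (3S,4aR)-7-hydroxy-2,2-dimethyl-4a,8-bis(3-methylbut-2-en-1-yl)-3-(phenylsulfanyl)-3,4-dihydro-2H-chromen-5(4aH)-one; 21 2-methylpropanoic acid (isobutyric acid)
Product: 23 (3S,4aR)-7-hydroxy-2,2-dimethyl-4a,8-bis(3-methylbut-2-en-1-yl)-6-(2-methylpropanoyl)-3-(phenylsulfanyl)-3,4-dihydro-2H-chromen-5(4aH)-one, via enol isobutyrate 22 (not isolated)
Conditions: 21, dicyclohexylcarbodiimide (DCC), 4-(dimethylamino)pyridine (DMAP, 0.3 equiv), CH2Cl2, 20 °C
Reagents that add atoms: none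
Why: Carbodiimide-mediated O-acylation of the cyclic 1,3-dione enol followed by DMAP-mediated O-to-C acyl migration (Steglich-type C-acylation of cyclic 1,3-diones) should place the isobutyryl group on C6, the only carbon between the two carbonyl groups.

Step 9
Reactants: 23 (3S,4aR)-7-hydroxy-2,2-dimethyl-4a,8-bis(3-methylbut-2-en-1-yl)-6-(2-methylpropanoyl)-3-(phenylsulfanyl)-3,4-dihydro-2H-chromen-5(4aH)-one
Product: 25 (4aR)-7-hydroxy-2,2-dimethyl-4a,8-bis(3-methylbut-2-en-1-yl)-6-(2-methylpropanoyl)-2H-chromen-5(4aH)-one, via sulfoxide 24 (not isolated)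
Conditions: mCPBA (1.0 equiv), CH2Cl2, −78 °C; then toluene, NaHCO3, 100 °C
Reagents that add atoms: none
Why: Chemoselective S-oxidation at low temperature and thermal syn-elimination of the sulfoxide (sulfoxide pyrolysis), which can only proceed toward C4 because C2 carries no hydrogen, should give the C3=C4 double bond and erase the auxiliary centre C3 without touching C4a.

**Compound list**

1 | 5-methylhex-4-enoic acid | CC(C)=CCCC(=O)O | starting material
2 | 2,6-di-tert-butyl-4-methylphenol (BHT) | Cc1cc(C(C)(C)C)c(O)c(C(C)(C)C)c1 | starting material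
3 | 5-methylhex-4-enoyl chloride | CC(C)=CCCC(=O)Cl | intermediate (not isolated)
4 | 2,6-di-tert-butyl-4-methylphenyl 5-methylhex-4-enoate | CC(C)=CCCC(=O)Oc1c(C(C)(C)C)cc(C)cc1C(C)(C)C | intermediate
5 | 2,6-di-tert-butyl-4-methylphenyl 3-[(2R)-3,3-dimethyloxiran-2-yl]propanoate | O=C(CC[C@H]1OC1(C)C)Oc2c(C(C)(C)C)cc(C)cc2C(C)(C)C | intermediate
6 | benzenethiol (thiophenol) | Sc1ccccc1 | starting material
7 | 2,6-di-tert-butyl-4-methylphenyl (4S)-5-hydroxy-5-methyl-4-(phenylsulfanyl)hexanoate | O=C(CC[C@H](Sc1ccccc1)C(C)(C)O)Oc2c(C(C)(C)C)cc(C)cc2C(C)(C)C | intermediate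
8 | 1-bromo-3-methylbut-2-ene (prenyl bromide) | CC(C)=CCBr | starting material
9 | 2,6-di-tert-butyl-4-methylphenyl (2RS,4S)-5-hydroxy-5-methyl-2-(3-methylbut-2-en-1-yl)-4-(phenylsulfanyl)hexanoate | O=C(C(CC=C(C)C)C[C@H](Sc1ccccc1)C(C)(C)O)Oc2c(C(C)(C)C)cc(C)cc2C(C)(C)C | intermediate
10 | trichloroethene | ClC=C(Cl)Cl | starting material
11 | 2,6-di-tert-butyl-4-methylphenyl (2RS,4S)-5-{[(E)-1,2-dichloroethenyl]oxy}-5-methyl-2-(3-methylbut-2-en-1-yl)-4-(phenylsulfanyl)hexanoate | O=C(C(CC=C(C)C)C[C@H](Sc1ccccc1)C(C)(C)O/C(Cl)=C\Cl)Oc2c(C(C)(C)C)cc(C)cc2C(C)(C)C | intermediate (not isolated)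
12 | lithium acetylide of the ethynyl ether derived from 11 | O=C(C(CC=C(C)C)C[C@H](Sc1ccccc1)C(C)(C)OC#C[Li])Oc2c(C(C)(C)C)cc(C)cc2C(C)(C)C | intermediate (not isolated)
13 | 2,6-di-tert-butyl-4-methylphenyl (2RS,4S)-5-methyl-5-[(5-methylhex-4-en-1-yn-1-yl)oxy]-2-(3-methylbut-2-en-1-yl)-4-(phenylsulfanyl)hexanoate | O=C(C(CC=C(C)C)C[C@H](Sc1ccccc1)C(C)(C)OC#CCC=C(C)C)Oc2c(C(C)(C)C)cc(C)cc2C(C)(C)C | intermediate
14 | potassium enolate of ester 13 | [K+].[O-]C(Oc1c(C(C)(C)C)cc(C)cc1C(C)(C)C)=C(CC=C(C)C)C[C@H](Sc2ccccc2)C(C)(C)OC#CCC=C(C)C | intermediate (not isolated)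
15 | (4S)-5-methyl-5-[(5-methylhex-4-en-1-yn-1-yl)oxy]-2-(3-methylbut-2-en-1-yl)-4-(phenylsulfanyl)hex-1-en-1-one (ketene) | O=C=C(CC=C(C)C)C[C@H](Sc1ccccc1)C(C)(C)OC#CCC=C(C)C | intermediate (not isolated)
16 | (4S,6R)-3,3-dimethyl-6,8-bis(3-methylbut-2-en-1-yl)-4-(phenylsulfanyl)-2-oxabicyclo[4.2.0]oct-1(8)-en-7-one | O=C1C(CC=C(C)C)=C2OC(C)(C)[C@@H](Sc3ccccc3)C[C@@]12CC=C(C)C | intermediate
17 | ethyl acetate | CCOC(C)=O | starting material
18 | lithium 7-(2-ethoxy-2-oxoethyl)-3,3-dimethyl-6,8-bis(3-methylbut-2-en-1-yl)-4-(phenylsulfanyl)-2-oxabicyclo[4.2.0]oct-1(8)-en-7-olate (C4 and C6 as in 16) | [Li+].[O-]C1(CC(=O)OCC)C(CC=C(C)C)=C2OC(C)(C)[C@@H](Sc3ccccc3)C[C@@]12CC=C(C)C | intermediate (not isolated)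
19 | lithium dienolate from ring opening of 18 (O–C7=C8–C8a=C4a, ring A as 3,4-dihydro-2H-pyran) | [Li+].[O-]C(CC(=O)OCC)=C(CC=C(C)C)C1=C(CC=C(C)C)C[C@H](Sc2ccccc2)C(C)(C)O1 | intermediate (not isolated)
20 | (3S,4aR)-7-hydroxy-2,2-dimethyl-4a,8-bis(3-methylbut-2-en-1-yl)-3-(phenylsulfanyl)-3,4-dihydro-2H-chromen-5(4aH)-one | O=C1C=C(O)C(CC=C(C)C)=C2OC(C)(C)[C@@H](Sc3ccccc3)C[C@@]12CC=C(C)C | intermediate
21 | 2-methylpropanoic acid (isobutyric acid) | CC(C)C(=O)O | starting material
22 | (3S,4aR)-2,2-dimethyl-4a,8-bis(3-methylbut-2-en-1-yl)-5-oxo-3-(phenylsulfanyl)-3,4,4a,5-tetrahydro-2H-chromen-7-yl 2-methylpropanoate | O=C1C=C(OC(=O)C(C)C)C(CC=C(C)C)=C2OC(C)(C)[C@@H](Sc3ccccc3)C[C@@]12CC=C(C)C | intermediate (not isolated)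
23 | (3S,4aR)-7-hydroxy-2,2-dimethyl-4a,8-bis(3-methylbut-2-en-1-yl)-6-(2-methylpropanoyl)-3-(phenylsulfanyl)-3,4-dihydro-2H-chromen-5(4aH)-one | O=C1C(C(=O)C(C)C)=C(O)C(CC=C(C)C)=C2OC(C)(C)[C@@H](Sc3ccccc3)C[C@@]12CC=C(C)C | intermediate
24 | (3S,4aR)-7-hydroxy-2,2-dimethyl-4a,8-bis(3-methylbut-2-en-1-yl)-6-(2-methylpropanoyl)-3-(phenylsulfinyl)-3,4-dihydro-2H-chromen-5(4aH)-one (sulfur epimers) | O=C1C(C(=O)C(C)C)=C(O)C(CC=C(C)C)=C2OC(C)(C)[C@@H](S(=O)c3ccccc3)C[C@@]12CC=C(C)C | intermediate (not isolated)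
25 | (4aR)-7-hydroxy-2,2-dimethyl-4a,8-bis(3-methylbut-2-en-1-yl)-6-(2-methylpropanoyl)-2H-chromen-5(4aH)-one | CC(C)=CCC1=C2OC(C)(C)C=C[C@@]2(CC=C(C)C)C(=O)C(C(=O)C(C)C)=C1O | target

**Totals.** Total step count: 9. Longest linear sequence: 9 steps (1 → 25).

**Steps most likely to fail**

1. Step 7 (Proposed new method). The enolate addition may revert, the enolate may instead attack C8a and open ring A by addition–elimination, proton transfer from C6 may quench the dienolate before the Claisen closure, or the facial bias at C4a may be insufficient. The fallback sets out from 16 and comes back at 20 with separate, known operations. Reformatsky addition of ethyl bromoacetate (Zn, THF) should give ethyl 2-[7-hydroxy-3,3-dimethyl-6,8-bis(3-methylbut-2-en-1-yl)-4-(phenylsulfanyl)-2-oxabicyclo[4.2.0]oct-1(8)-en-7-yl]acetate F1. Neutral thermal electrocyclic ring opening of this cyclobutenol (toluene, 80 °C) with tautomerisation should give the ring-opened β-keto ester ethyl 4-[(5S)-6,6-dimethyl-3-(3-methylbut-2-en-1-yl)-5-(phenylsulfanyl)oxan-2-ylidene]-7-methyl-3-oxooct-6-enoate F2. A separate Dieckmann condensation through its dianion (KOtBu, 2.2 equiv, THF) should then close ring B to 20 under the same C3 control.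

2. Step 6. The base may deprotonate the allylic–propargylic CH2 beside C8, the tertiary ynol ether may fragment on warming, or the ketene may be consumed by dimerisation or aryloxide return before ring closure. The fallback sets out from 9 and comes back at 16; it also avoids the tethered ynol ether of step 5.
   - The tertiary hydroxyl is silylated (Me3SiCl, imidazole, DMF) to the trimethylsilyl ether F3.
   - Its potassium enolate (KN(SiMe3)2, THF, −78 °C) is warmed with 1-ethoxy-5-methylhex-4-en-1-yne F4 (from ethoxyethyne, n-BuLi and prenyl bromide). The released ketene should undergo the intermolecular ketene–ynol ether [2+2], forming the same two carbon–carbon bonds together, to give 3-ethoxy-2,4-bis(3-methylbut-2-en-1-yl)-4-[(2S)-3-methyl-2-(phenylsulfanyl)-3-(trimethylsilyloxy)butyl]cyclobut-2-en-1-one F5.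
   - Bu4NF (THF) frees the tertiary alkoxide, which should close ring A by intramolecular addition–elimination at C8a with loss of ethoxide (vinylogous transesterification). This gives 16 together with its C6 epimer (4S,6S)-3,3-dimethyl-6,8-bis(3-methylbut-2-en-1-yl)-4-(phenylsulfanyl)-2-oxabicyclo[4.2.0]oct-1(8)-en-7-one F6; both converge in step 7.

3. Step 9. At 100 °C the C4a prenyl group may migrate sigmatropically, benzenesulfenic acid may add to the finished enolised triketone or its prenyl groups, or over-oxidation may occur. The fallback sets out from 20 and comes back at 25, with the alkene made before the acyl group so that the finished triketone is never heated. Oxidation of 20 (mCPBA, CH2Cl2, −78 °C) should give the sulfoxide F7. Thermolysis (toluene, 90 °C, methyl propiolate as sulfenic acid trap) should give (4aR)-7-hydroxy-2,2-dimethyl-4a,8-bis(3-methylbut-2-en-1-yl)-2H-chromen-5(4aH)-one F8. C-acylation with 21 (DCC, DMAP, CH2Cl2, 20 °C) through the enol isobutyrate F9 should then give 25.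

**Further compounds**

F1 | step 7 | ethyl 2-[7-hydroxy-3,3-dimethyl-6,8-bis(3-methylbut-2-en-1-yl)-4-(phenylsulfanyl)-2-oxabicyclo[4.2.0]oct-1(8)-en-7-yl]acetate (C4 and C6 as in 16) | CCOC(=O)CC1(O)C(CC=C(C)C)=C2OC(C)(C)[C@@H](Sc3ccccc3)C[C@@]12CC=C(C)C
F2 | step 7 | ethyl 4-[(5S)-6,6-dimethyl-3-(3-methylbut-2-en-1-yl)-5-(phenylsulfanyl)oxan-2-ylidene]-7-methyl-3-oxooct-6-enoate | CCOC(=O)CC(=O)C(CC=C(C)C)=C1OC(C)(C)[C@@H](Sc2ccccc2)CC1CC=C(C)C
F3 | step 6 | 2,6-di-tert-butyl-4-methylphenyl (2RS,4S)-5-methyl-2-(3-methylbut-2-en-1-yl)-4-(phenylsulfanyl)-5-(trimethylsilyloxy)hexanoate | O=C(C(CC=C(C)C)C[C@H](Sc1ccccc1)C(C)(C)O[Si](C)(C)C)Oc2c(C(C)(C)C)cc(C)cc2C(C)(C)C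
F4 | step 6 | 1-ethoxy-5-methylhex-4-en-1-yne | CCOC#CCC=C(C)C
F5 | step 6 | 3-ethoxy-2,4-bis(3-methylbut-2-en-1-yl)-4-[(2S)-3-methyl-2-(phenylsulfanyl)-3-(trimethylsilyloxy)butyl]cyclobut-2-en-1-one | O=C1C(CC=C(C)C)=C(OCC)C1(CC=C(C)C)C[C@H](Sc2ccccc2)C(C)(C)O[Si](C)(C)C
F6 | step 6 | (4S,6S)-3,3-dimethyl-6,8-bis(3-methylbut-2-en-1-yl)-4-(phenylsulfanyl)-2-oxabicyclo[4.2.0]oct-1(8)-en-7-one | O=C1C(CC=C(C)C)=C2OC(C)(C)[C@@H](Sc3ccccc3)C[C@]12CC=C(C)C
F7 | step 9 | (3S,4aR)-7-hydroxy-2,2-dimethyl-4a,8-bis(3-methylbut-2-en-1-yl)-3-(phenylsulfinyl)-3,4-dihydro-2H-chromen-5(4aH)-one | O=C1C=C(O)C(CC=C(C)C)=C2OC(C)(C)[C@@H](S(=O)c3ccccc3)C[C@@]12CC=C(C)C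
F8 | step 9 | (4aR)-7-hydroxy-2,2-dimethyl-4a,8-bis(3-methylbut-2-en-1-yl)-2H-chromen-5(4aH)-one | O=C1C=C(O)C(CC=C(C)C)=C2OC(C)(C)C=C[C@@]12CC=C(C)C
F9 | step 9 | (4aR)-2,2-dimethyl-4a,8-bis(3-methylbut-2-en-1-yl)-5-oxo-4a,5-dihydro-2H-chromen-7-yl 2-methylpropanoate | O=C1C=C(OC(=O)C(C)C)C(CC=C(C)C)=C2OC(C)(C)C=C[C@@]12CC=C(C)C
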